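The route rests on reading ring methine C8 as the inner carbon of a former (E)-C7=C8 styrene. C8 is bonded both to ring carbon C8' and to the ring A carbinol C7. The C8–C8' and C7–O bonds therefore sit on neighbouring carbons, in the relationship left by an anti addition. One enantioselective gold-catalysed hydroxycyclisation closes the oxolane ring, installs the C7 hydroxyl and sets C7 and C8. It leaves C7' as an exocyclic methylene, on which ring A' and the last stereocentre C8' are added. Its precursor is an achiral, benzyl-protected (E)-coniferyl propargyl ether with a terminal alkyne, three steps from O-benzylvanillin.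

Key step: step 4

Numbering: lignan locants are used. C7 is the carbinol on ring A, C8 and C8' are the ring methines, C9 and C9' are the ring OCH2 groups, and C7' is the benzyl carbon on ring A'.
Configuration: the target SMILES reads as 7R,8R,8'R, with the C8 and C8' substituents trans on the oxolane ring.
Assumption: the sense of induction of the digold catalyst on this ether-tethered enyne cannot be predicted safely. The (R)-ligand is written, and the equally available (S)-ligand replaces it, with no other change, if a trial run gives the (7S,8S) alcohol.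

Step 1
Reactants: 1 4-(benzyloxy)-3-methoxybenzaldehyde; 2 triethyl phosphonoacetate
Product: 3 ethyl (E)-3-[4-(benzyloxy)-3-methoxyphenyl]prop-2-enoate
Conditions: NaH, THF, 0 °C → rt
Reagents that add atoms: none
Why: Horner–Wadsworth–Emmons olefination, in which the stabilised phosphonate anion adds reversibly to the aromatic aldehyde and collapses through the less crowded oxaphosphetane, so the (E)-cinnamate needed for the later anti addition should form almost exclusively while the benzyl ether stays inert.

Step 2
Reactants: 3 ethyl (E)-3-[4-(benzyloxy)-3-methoxyphenyl]prop-2-enoate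
Product: 4 (E)-3-[4-(benzyloxy)-3-methoxyphenyl]prop-2-en-1-ol
Conditions: i-Bu2AlH (2.5 equiv), CH2Cl2, −78 → 0 °C; aq. potassium sodium tartrate
Reagents that add atoms: none
Why: 1,2-reduction of a conjugated ester by a neutral aluminium hydride, which delivers both hydrides to the carbonyl carbon and leaves the double bond, its E geometry and the benzyl ether untouched.

Step 3
Reactants: 4 (E)-3-[4-(benzyloxy)-3-methoxyphenyl]prop-2-en-1-ol; 5 propargyl bromide
Product: 6 (E)-1-(benzyloxy)-2-methoxy-4-[3-(prop-2-yn-1-yloxy)prop-1-en-1-yl]benzene
Conditions: NaH, n-Bu4NI (cat.), THF, 0 °C → rt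
Reagents that add atoms: none
Why: Williamson ether synthesis, in which the primary allylic alkoxide displaces bromide at the unhindered propargylic carbon (SN2) and iodide catalysis keeps the temperature low enough that alkyne-to-allene isomerisation should not start.

Step 4
Reactants: 6 (E)-1-(benzyloxy)-2-methoxy-4-[3-(prop-2-yn-1-yloxy)prop-1-en-1-yl]benzene
Product: 7 (R)-[4-(benzyloxy)-3-methoxyphenyl][(R)-4-methylenetetrahydrofuran-3-yl]methanol
Conditions: (R)-DTBM-MeO-BIPHEP(AuCl)2 (3 mol %), AgOTf (6 mol %), 1,4-dioxane/H2O 6:1, rt; Et3N quench
Reagents that add atoms: water, O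
Why: The cationic monovalent gold centre freed by AgOTf binds the terminal alkyne, styrene carbon C8 attacks the internal alkyne carbon C8', and the resulting cyclopropyl gold carbene, whose positive charge rests mainly on benzylic C7, is opened by water at C7 on the side away from the new C8–C8' bond before protodeauration of the alkenylgold releases the C7' methylene. The closest known reaction type is the gold- or platinum-catalysed hydroxy- and alkoxycyclisation of 1,6-enynes, which covers ether-tethered cinnamyl propargyl ethers and enantioselective variants with atropisomeric bisphosphine digold chlorides. The oxolane ring (O, C9, C8, C8', C9') closes in the 5-exo-dig mode. The relative configuration of C7 and C8 follows from the stereospecific anti addition of carbon and oxygen across the E double bond, which gives the like pair (7R,8R or 7S,8S), and the absolute configuration follows from the chiral bisphosphine, which decides which alkene face meets the gold-bound alkyne. The step needs exo rather than 6-endo closure, attack of water at C7 rather than at the alkyne, and no ionisation of the product; the unsubstituted alkyne terminus and the 4-benzyloxy-3-methoxyphenyl donor on C7 secure the first two, and room temperature with an amine quench guards the third.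

Step 5
Reactants: 7 (R)-[4-(benzyloxy)-3-methoxyphenyl][(R)-4-methylenetetrahydrofuran-3-yl]methanol; 8 1-(benzyloxy)-4-bromo-2-methoxybenzene
Product: 9 (R)-[4-(benzyloxy)-3-methoxyphenyl]{(3R,4Z)-4-[4-(benzyloxy)-3-methoxybenzylidene]tetrahydrofuran-3-yl}methanol
Conditions: Pd2(dba)3 (2.5 mol %), [HP(t-Bu)3]BF4 (10 mol %), Cy2NMe (1.5 equiv), 1,4-dioxane, 60 °C
Reagents that add atoms: none
Why: Mizoroki–Heck arylation of a 1,1-disubstituted alkene, in which the arylpalladium bromide places ring A' on the unsubstituted C7' and syn β-hydride elimination from C7' gives the conjugated benzylidene with ring A' turned away from C8 (Z); the bulky electron-rich phosphine lets the donor-substituted bromide react at moderate temperature, the hindered amine strips HBr from palladium quickly so the double bond should not walk towards C8, and any E isomer or C8'=C9' isomer keeps C8' sp2 and converges on 10 in step 6.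

Step 6
Reactants: 9 (R)-[4-(benzyloxy)-3-methoxyphenyl]{(3R,4Z)-4-[4-(benzyloxy)-3-methoxybenzylidene]tetrahydrofuran-3-yl}methanol
Product: 10 (R)-[4-(benzyloxy)-3-methoxyphenyl]{(3R,4R)-4-[4-(benzyloxy)-3-methoxybenzyl]tetrahydrofuran-3-yl}methanol
Conditions: [Ir(cod)(PCy3)(py)]PF6 (5 mol %), H2 (1 atm), CH2Cl2, rt
Reagents that add atoms: none
Why: Hydroxyl-directed homogeneous hydrogenation, in which the C7 hydroxyl binds the cationic iridium dihydride and holds it on the ring face that carries the C8 side chain, so hydrogen reaches C8' from that face, C8'–H ends cis to the C8–C7 bond and the new benzyl group trans to it (8'R), while this catalyst does not cleave aryl benzyl ethers.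

Step 7
Reactants: 10 (R)-[4-(benzyloxy)-3-methoxyphenyl]{(3R,4R)-4-[4-(benzyloxy)-3-methoxybenzyl]tetrahydrofuran-3-yl}methanol
Product: 11 4-[(R)-hydroxy{(3R,4R)-4-[(4-hydroxy-3-methoxyphenyl)methyl]oxolan-3-yl}methyl]-2-methoxyphenol (target, 7R,8R,8'R)
Conditions: H2 (1 atm), 10% Pd/C, NaHCO3, EtOAc/EtOH, rt
Reagents that add atoms: none
Why: Catalytic hydrogenolysis, in which aryl benzyl ethers are cleaved on palladium far faster than a secondary benzylic alcohol under buffered neutral conditions at one atmosphere, so stopping after two equivalents of hydrogen should free both phenols and leave C7–OH and all three stereocentres unchanged.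

Compound list
1 | 4-(benzyloxy)-3-methoxybenzaldehyde (O-benzylvanillin) | COc1cc(C=O)ccc1OCc1ccccc1 | starting material
2 | triethyl phosphonoacetate | CCOC(=O)CP(=O)(OCC)OCC | starting material
3 | ethyl (E)-3-[4-(benzyloxy)-3-methoxyphenyl]prop-2-enoate | CCOC(=O)/C=C/c1ccc(OCc2ccccc2)c(OC)c1 | intermediate
4 | (E)-3-[4-(benzyloxy)-3-methoxyphenyl]prop-2-en-1-ol | OC/C=C/c1ccc(OCc2ccccc2)c(OC)c1 | intermediate
5 | propargyl bromide | C#CCBr | starting material
6 | (E)-1-(benzyloxy)-2-methoxy-4-[3-(prop-2-yn-1-yloxy)prop-1-en-1-yl]benzene | C#CCOC/C=C/c1ccc(OCc2ccccc2)c(OC)c1 | intermediate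
7 | (R)-[4-(benzyloxy)-3-methoxyphenyl][(R)-4-methylenetetrahydrofuran-3-yl]methanol | C=C1COC[C@@H]1[C@@H](O)c1ccc(OCc2ccccc2)c(OC)c1 | intermediate
8 | 1-(benzyloxy)-4-bromo-2-methoxybenzene | COc1cc(Br)ccc1OCc1ccccc1 | starting material
9 | (R)-[4-(benzyloxy)-3-methoxyphenyl]{(3R,4Z)-4-[4-(benzyloxy)-3-methoxybenzylidene]tetrahydrofuran-3-yl}methanol | COc1cc(/C=C2\COC[C@@H]2[C@@H](O)c2ccc(OCc3ccccc3)c(OC)c2)ccc1OCc1ccccc1 | intermediate
10 | (R)-[4-(benzyloxy)-3-methoxyphenyl]{(3R,4R)-4-[4-(benzyloxy)-3-methoxybenzyl]tetrahydrofuran-3-yl}methanol | COc1cc(C[C@H]2COC[C@@H]2[C@@H](O)c2ccc(OCc3ccccc3)c(OC)c2)ccc1OCc1ccccc1 | intermediate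
11 | 4-[(R)-hydroxy{(3R,4R)-4-[(4-hydroxy-3-methoxyphenyl)methyl]oxolan-3-yl}methyl]-2-methoxyphenol | COc1cc(C[C@H]2COC[C@@H]2[C@@H](O)c2ccc(O)c(OC)c2)ccc1O | target

Total step count: 7. Longest linear sequence: 7 steps (1 → 3 → 4 → 6 → 7 → 9 → 10 → 11).

Steps most likely to fail

Step 4. The chiral digold catalyst may discriminate poorly between the two alkene faces of an ether-tethered enyne. The strongly stabilised benzylic cation may also rotate before water arrives, which would erode the anti stereospecificity. The fallback gives up catalyst control in favour of a classical resolution.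
- Setting out from 6, the cyclisation is run with achiral Ph3PAuNTf2 in aqueous dioxane. This gives racemic (R*)-[4-(benzyloxy)-3-methoxyphenyl][(R*)-4-methylenetetrahydrofuran-3-yl]methanol F1.
- Steglich esterification with (S)-2-methoxy-2-phenylacetic acid (DCC, DMAP, CH2Cl2) gives the (7R,8R) methoxyphenylacetate F2 and the (7S,8S) methoxyphenylacetate F3. These are separated by chromatography or crystallisation.
- Saponification of F2 (LiOH, THF/H2O, 0 °C) comes back to the route at 7.

Step 5. The tertiary alkylpalladium intermediate has β-hydrogens at C7', C9' and C8. Elimination or chain walking towards C8 would erase that stereocentre, and premature migration of the methylene would stop the arylation. The fallback forms the aryl–C7' bond without any alkylpalladium species.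
- Setting out from 7, cross-metathesis is run with vinylboronic acid pinacol ester (second-generation Hoveyda–Grubbs catalyst, CH2Cl2, reflux). This gives (R)-[4-(benzyloxy)-3-methoxyphenyl]{(3R,4Z)-4-[(4,4,5,5-tetramethyl-1,3,2-dioxaborolan-2-yl)methylidene]oxolan-3-yl}methanol F4.
- Suzuki–Miyaura coupling of F4 with 8 (PdCl2(dppf), K3PO4, dioxane/H2O, 60 °C) keeps the position and geometry of the double bond. It comes back to the route at 9.

Step 6. The hindered secondary hydroxyl may bind iridium too weakly, so that undirected delivery of hydrogen from the opposite face competes and facial selectivity is poor. Acidic iridium hydrides may also ionise the benzylic C7–O bond. The fallback moves the source of stereocontrol from the substrate to the catalyst.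
- Setting out again from 9, an asymmetric hydrogenation is run with a chiral iridium N,P complex such as [Ir(cod)(t-Bu-PHOX)][B(3,5-(CF3)2C6H3)4] (H2, CH2Cl2).
- This catalyst class is established for trisubstituted aryl alkenes. The catalyst enantiomer is chosen so that its own facial preference coincides with the hydroxyl-bearing face (matched double stereodifferentiation).
- The fallback comes back to the route at 10 and makes no new compound.

Further compounds
F1 | step 4 | racemic (R*)-[4-(benzyloxy)-3-methoxyphenyl][(R*)-4-methylenetetrahydrofuran-3-yl]methanol | C=C1COC[C@@H]1[C@@H](O)c1ccc(OCc2ccccc2)c(OC)c1.C=C1COC[C@H]1[C@H](O)c1ccc(OCc2ccccc2)c(OC)c1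
F2 | step 4 | (R)-[4-(benzyloxy)-3-methoxyphenyl][(R)-4-methylenetetrahydrofuran-3-yl]methyl (S)-2-methoxy-2-phenylacetate | C=C1COC[C@@H]1[C@@H](OC(=O)[C@@H](OC)c1ccccc1)c1ccc(OCc2ccccc2)c(OC)c1
F3 | step 4 | (S)-[4-(benzyloxy)-3-methoxyphenyl][(S)-4-methylenetetrahydrofuran-3-yl]methyl (S)-2-methoxy-2-phenylacetate | C=C1COC[C@H]1[C@H](OC(=O)[C@@H](OC)c1ccccc1)c1ccc(OCc2ccccc2)c(OC)c1
F4 | step 5 | (R)-[4-(benzyloxy)-3-methoxyphenyl]{(3R,4Z)-4-[(4,4,5,5-tetramethyl-1,3,2-dioxaborolan-2-yl)methylidene]oxolan-3-yl}methanol | CC1(C)OB(/C=C2\COC[C@@H]2[C@@H](O)c2ccc(OCc3ccccc3)c(OC)c2)OC1(C)C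
F0 | step 6 | none | none
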